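## Structural features

The target 19 (C25H42O2) is a monocyclic sesterterpenoid. Its single fourteen-membered carbocycle is numbered here from the ring stereocentre C1 through C2, C3=C4, C5, C6, C7=C8, C9, C10, C11=C12, C13 and C14. C4 carries the hydroxymethyl carbon C20, C8 and C12 carry methyl groups, and C1 carries the exocyclic carbinol carbon C15, which bears OH, a methyl group (C23) and the homoprenyl chain C16–C17–C18=C19(CH3)2.

The three ring alkenes are trisubstituted and stand in 1,5-relationships. The ring chain runs trans through C3=C4 (Z only by the CIP rank of C20, so C2 is cis to C20) and through C7=C8 (E), but cis through C11=C12 (Z). The only stereocentres, C1 (R) and C15 (R), are direct neighbours, one in the ring and one outside it.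

They cannot be set by induction from each other. The two ring arms at C1 (C2H2–CH= and C14H2–CH2) and the two alkyl groups at C15 (CH3 and CH2R) are nearly alike in size, so the pair has to come from a stereospecific event. The fragile points are the skipped polyene and the tertiary and allylic alcohols, which ionise or cyclise under acid. The Z alkene is also fragile, because any allyl cation, radical or π-allyl metal species at C10 or C13 would scramble it.

The real difficulty is closing a ring that holds no heteroatom or carbonyl group for a conventional macrocyclisation, while keeping three alkene geometries and fixing the C1/C15 pair in the absolute sense.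

The key step exploits the array HO–C15–C1–C2–C3=C4. The C15–O and C1–C2 bonds lie anti across what would be an E alkene C1=C15. This is the retron of an SN2 opening of a trans-epoxide at C1 by an allyl anion centred on C2. C1–C2 is also the bond that the terpene cyclase is presumed to form, made here with inverted polarity.

## Logic of the disconnections

**19 to 18.** The C2–H bond is traced back to a C2–S(phenyl) bond. No skeletal bond is cut; sulfur is the price of making C2 a carbanion. The gain is an acidifying group that leaves no atom behind. The forward step must cleave C–S reductively, protonate the allyl system at C2 and not at C4, and keep C2 cis to C20.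

**18 to 16 (through 17).** The ring bond C1–C2 is cut and the C15 oxygen is reconnected to C1 as an epoxide.
- This is the only ring bond whose formation can also write both stereocentres, C1 by inversion and C15 by retention.
- The ring and the mutual control of two look-alike centres disappear. What remains is an acyclic chain with one trans-epoxide, whose two centres come from one reagent-controlled reaction on an E alkene.
- The forward step needs an anion localised on C2, attack at the secondary and not the fully substituted epoxide carbon, and ring closure faster than intermolecular opening.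

**16 to 15 to 13.** The C2–S bond and then the C2–O and C20–O bonds are removed, which leaves the 2-substituted 1,3-diene C2=C3–C4=C20.
- A metal-mediated 1,4-addition to the s-cis diene puts C2 and C20 on the same side of the new C3=C4 bond by mechanism. Olefination would fight the thermodynamic preference here.
- The oxygenated, geometry-sensitive terminus becomes a plain hydrocarbon diene.
- The forward steps must react at the diene only and must tell the C2 hydroxyl from the C20 hydroxyl.

**13 to 10 and 11.** The C16–C17 bond is cut. C16 is the carbon that carried the hydroxyl needed to direct the asymmetric epoxidation, so the tail has to arrive after that step. The gain is a C5 unit that is bought. The forward step needs displacement at the primary carbon next to the epoxide, through the unsubstituted end of the allyl nucleophile, with the epoxide left closed.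

**10 to 9 to 8 to 7.** The sulfonate, the epoxide oxygen and the C16 oxygen are removed in turn.
- The terminal isopropylidene group of 7 is the most reactive site for allylic oxidation and gives the E-2-methylallylic alcohol that the asymmetric epoxidation handles best.
- All heteroatoms and both stereocentres vanish into an achiral hydrocarbon.
- The forward steps need terminal site selectivity in the oxidation and face selectivity by the tartrate.

**7 to 3 and 5.** The doubly allylic bond C9–C10 is cut. This splits C20 into two C10 halves that each lie one or two steps from a commodity monoterpene. The Z alkene C11=C12 is bought with 4, and the E alkene C7=C8 and the diene are bought with 1. The forward step needs head-to-head allyl–allyl coupling without allylic transposition and without E/Z leakage.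

**3 to 2 to 1, and 5 to 4.** These are functional group changes only: bromide from alcohol from the E methyl group of 1, and chloride from the alcohol 4. Both substitutions must preserve geometry.

## Other disconnections considered

**Alternative 1:** The cut that comes to mind first is a ring alkene, most naturally the Z alkene C11=C12, with the C1/C15 pair installed beforehand. The forward key step is ring-closing metathesis of the acyclic pentaene diol A1 with a second-generation Grubbs catalyst.
- Nothing in a nearly strain-free fourteen-membered ring favours the Z isomer of a trisubstituted alkene, and the reaction would run under thermodynamic control.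
- The alkylidene formed at C12 sits in a 1,7-relationship to C3=C4, so closure to a six-membered ring with loss of half the chain should be faster than macrocyclisation.
- The ring closure does nothing for C1 and C15, which would cost separate steps.
- The chosen plan closes the ring at the stereocentre and touches no alkene.

**Alternative 2:** The same bond C1–C2 can be formed by a [2,3]-Wittig ring contraction. In the seventeen-membered bis-allylic ether A2, oxygen bridges C2 and C23. Deprotonation at C2 should give the fourteen-membered carbocycle A3, with a hydroxyl on C2 and a methylidene group C15=C23. The ether closure is easy and the shift sets C1.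
- A3 keeps a C2 hydroxyl that is allylic to C3=C4 and must be deleted without transposition.
- C15 is left as a 1,1-disubstituted alkene, whose hydration has no stereospecific link to C1.
- A2 demands oxygenation of C23, the inner methyl group of an internal alkene, for which no direct reaction exists.
- At least four more steps and one uncontrolled stereocentre result.

**Alternative 3:** The literal copy of the biosynthesis forms C1–C2 in the natural polarity. The C2 oxygen of the achiral acyclic pentaene diol A4 (as an ester) is ionised, the C1=C15 alkene attacks the allyl cation, and water captures the C15 cation.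
- A4 holds no element that could fix the absolute configuration.
- The open C15 cation can rotate or lose a proton before capture.
- The nearer C7=C8 alkene and the C20 hydroxyl compete for the allyl cation.
- Acid endangers the product itself.
- The chosen plan keeps the bond and the anti stereochemistry of this step but stores both centres in an epoxide and runs under base.

Key step: step 11

Remark on the chemistry: in every acyclic intermediate each carbon keeps the locant it will have in 19.

## Steps

Step 1
Reactants: 1 β-myrcene (7-methyl-3-methylideneocta-1,6-diene)
Product: 2 (2E)-2-methyl-6-methylideneocta-2,7-dien-1-ol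
Conditions: SeO2 (cat.), salicylic acid (cat.), t-BuOOH, CH2Cl2, 0 °C to rt
Reagents that add atoms: tert-butyl hydroperoxide, CC(C)(C)OO
Why: Riley-type allylic oxidation (ene reaction, then [2,3]-shift) attacks the electron-rich trisubstituted alkene and by the usual rule oxidises the methyl group trans to the chain, which gives the E allylic alcohol at C9; the conjugated diene is the poorer ene partner and should stay intact.

Step 2
Reactants: 2 (2E)-2-methyl-6-methylideneocta-2,7-dien-1-ol
Product: 3 (6E)-8-bromo-7-methyl-3-methylideneocta-1,6-diene
Conditions: CBr4, PPh3, CH2Cl2, 0 °C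
Reagents that add atoms: carbon tetrabromide, BrC(Br)(Br)Br
Why: Appel reaction; SN2 displacement of the alkoxyphosphonium ion under neutral conditions should give the primary allylic bromide without allylic shift or loss of the E geometry.

Step 3
Reactants: 4 nerol [(2Z)-3,7-dimethylocta-2,6-dien-1-ol]
Product: 5 neryl chloride [(2Z)-1-chloro-3,7-dimethylocta-2,6-diene]
Conditions: NCS, Me2S, CH2Cl2, −30 to 0 °C
Reagents that add atoms: N-chlorosuccinimide, O=C1CCC(=O)N1Cl
Why: Corey–Kim chlorination; the alkoxysulfonium ion is displaced by chloride in an SN2 reaction under neutral conditions, which is the standard way to keep a Z allylic system unrearranged.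

Step 4
Reactants: 5 neryl chloride; 3 (6E)-8-bromo-7-methyl-3-methylideneocta-1,6-diene
Product: 7 (6E,10Z)-7,11,15-trimethyl-3-methylidenehexadeca-1,6,10,14-tetraene, via nerylbarium chloride 6 (not isolated)
Conditions: Li, biphenyl, BaI2, THF, rt; 5, −78 °C; then 3, −78 °C
Reagents that add atoms: barium diiodide, [Ba+2].[I-].[I-] (barium in 6 only)
Why: Allylbarium cross-coupling; reduced barium inserts into the allylic chloride at −78 °C to give a configurationally stable allylbarium that attacks allylic bromides through its unsubstituted α-carbon by direct displacement, so C9–C10 forms head to head and both the Z alkene of 5 and the E alkene of 3 are kept. The diene of 3 meets only the preformed organobarium and not the reducing metal.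

Step 5
Reactants: 7 (6E,10Z)-7,11,15-trimethyl-3-methylidenehexadeca-1,6,10,14-tetraene
Product: 8 (2E,6Z,10E)-2,6,10-trimethyl-14-methylidenehexadeca-2,6,10,15-tetraen-1-ol
Conditions: SeO2 (cat.), salicylic acid (cat.), t-BuOOH, CH2Cl2, 0 °C, stopped at partial conversion
Reagents that add atoms: tert-butyl hydroperoxide, CC(C)(C)OO
Why: Same Riley-type oxidation; in oligoprenyl chains the terminal isopropylidene group is the least hindered and most reactive site, and its E methyl group (C16) is the one oxidised, which gives the E-2-methylallylic alcohol needed for step 6.

Step 6
Reactants: 8 (2E,6Z,10E)-2,6,10-trimethyl-14-methylidenehexadeca-2,6,10,15-tetraen-1-ol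
Product: 9 {(2R,3R)-3-[(3Z,7E)-3,7-dimethyl-11-methylidenetrideca-3,7,12-trien-1-yl]-2-methyloxiran-2-yl}methanol
Conditions: Ti(OiPr)4 (cat.), D-(−)-diethyl tartrate (cat.), t-BuOOH, 4 Å molecular sieves, CH2Cl2, −20 °C
Reagents that add atoms: tert-butyl hydroperoxide, CC(C)(C)OO
Why: Sharpless asymmetric epoxidation; only the alkene that carries the allylic hydroxyl reacts, and E-2-methylallylic alcohols are among the best substrates. Syn delivery of oxygen to the E alkene fixes the relative configuration of C1 and C15, and the D-(−)-tartrate selects the face that gives the (R,R)-epoxide (the L-(+)-ester gives S,S in this substrate class).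

Step 7
Reactants: 9 {(2R,3R)-3-[(3Z,7E)-3,7-dimethyl-11-methylidenetrideca-3,7,12-trien-1-yl]-2-methyloxiran-2-yl}methanol
Product: 10 p-toluenesulfonate of 9
Conditions: TsCl, Et3N, DMAP (cat.), CH2Cl2, 0 °C
Reagents that add atoms: p-toluenesulfonyl chloride, Cc1ccc(cc1)S(=O)(=O)Cl
Why: Sulfonylation of a primary alcohol at oxygen; no bond to a stereocentre is touched. A sulfonate is chosen over an iodide because it cannot undergo halogen–metal exchange with fragmentation of the epoxide in step 8.

Step 8
Reactants: 10 p-toluenesulfonate of 9; 11 prenyl chloride (1-chloro-3-methylbut-2-ene)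
Product: 13 (2R,3R)-3-[(3Z,7E)-3,7-dimethyl-11-methylidenetrideca-3,7,12-trien-1-yl]-2-methyl-2-(4-methylpent-3-en-1-yl)oxirane, via prenylmagnesium chloride 12 (not isolated)
Conditions: Mg, THF, 0 °C (11 to 12); then 10, Li2CuCl4 (cat.), THF, −40 to 0 °C
Reagents that add atoms: magnesium, [Mg] (in 12 only)
Why: Copper-catalysed Grignard–sulfonate cross-coupling (Kochi type); the oxiranylmethyl sulfonate is activated for displacement and should react before the hindered trisubstituted epoxide is opened, and under copper catalysis γ,γ-disubstituted allyl Grignard reagents couple with primary electrophiles through the unsubstituted α-carbon. C15 keeps its four bonds, so the epoxide configuration is unchanged.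

Step 9
Reactants: 13 (2R,3R)-3-[(3Z,7E)-3,7-dimethyl-11-methylidenetrideca-3,7,12-trien-1-yl]-2-methyl-2-(4-methylpent-3-en-1-yl)oxirane
Product: 15 (2Z)-2-{(3E,7Z)-4,8-dimethyl-10-[(2R,3R)-3-methyl-3-(4-methylpent-3-en-1-yl)oxiran-2-yl]deca-3,7-dien-1-yl}but-2-ene-1,4-diol, via bis(pinacolboronate) 14 (not isolated)
Conditions: B2pin2, Pt(PPh3)4 (cat.), toluene, 80 °C; then H2O2, NaOH, THF, 0 °C
Reagents that add atoms: bis(pinacolato)diboron, CC1(C)OB(OC1(C)C)B1OC(C)(C)C(C)(C)O1 (boron in 14 only); hydrogen peroxide, OO
Why: Platinum-catalysed 1,4-diboration of a 1,3-diene; oxidative addition of B–B to zerovalent platinum, insertion of the s-cis diene and reductive elimination from the π-allyl complex place boron on C2 and C20 on the same side, so C3=C4 is born with C2 cis to C20. Isolated trisubstituted alkenes do not react, and basic peroxide replaces boron by oxygen without touching the hindered epoxide.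

Step 10
Reactants: 15 (2Z)-2-{(3E,7Z)-4,8-dimethyl-10-[(2R,3R)-3-methyl-3-(4-methylpent-3-en-1-yl)oxiran-2-yl]deca-3,7-dien-1-yl}but-2-ene-1,4-diol
Product: 16 (2Z)-2-{(3E,7Z)-4,8-dimethyl-10-[(2R,3R)-3-methyl-3-(4-methylpent-3-en-1-yl)oxiran-2-yl]deca-3,7-dien-1-yl}-4-(phenylsulfanyl)but-2-en-1-ol
Conditions: PhSSPh (1 equiv), Bu3P (1 equiv), THF, −20 to 0 °C
Reagents that add atoms: diphenyl disulfide, c1ccc(cc1)SSc1ccccc1
Why: Hata-type sulfenylation; an alkoxyphosphonium ion is displaced by thiolate in an SN2 reaction with retention of the alkene geometry. C2–OH is favoured twice, being the less hindered hydroxyl (C3 carries H, whereas C20 sits on the fully substituted C4) and sitting on a γ,γ-disubstituted allylic carbon that is the more reactive in displacement. The thiolate should outrun the neighbouring hydroxyl as nucleophile.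

Step 11
Reactants: 16 (2Z)-2-{(3E,7Z)-4,8-dimethyl-10-[(2R,3R)-3-methyl-3-(4-methylpent-3-en-1-yl)oxiran-2-yl]deca-3,7-dien-1-yl}-4-(phenylsulfanyl)but-2-en-1-ol
Product: 18 2-(phenylsulfanyl) derivative of 19 (C1 and C15 as in 19, both epimers at C2), via dilithio dianion 17 (not isolated)
Conditions: n-BuLi (2.2 equiv), DABCO, THF (0.003 M), −78 °C, then 0 °C; aq NH4Cl
Reagents that add atoms: n-butyllithium, [Li]CCCC (lithium in 17 only)
Why: The first equivalent of n-BuLi makes the C20 alkoxide and the second removes the most acidic C–H, the allylic proton at C2 next to sulfur, so that 17 is a dianion whose six-membered O–Li–C2 chelate holds C2 cis to C20 and cannot undergo 1,4-elimination, oxide being no leaving group. The carbanion then attacks C1 of the epoxide in an intramolecular SN2 reaction, the closest known reaction type being the closure of fourteen-membered carbocycles by thio-stabilised allyl anions on trisubstituted epoxides at the far end of polyprenyl chains. The ring closes in the 14-exo-tet mode, the breaking C1–O bond lying outside the new ring, which allows the collinear C2···C1–O arrangement without strain. C1 is set by inversion at the attacked carbon and C15 by retention of its C–O bond, so the (R,R)-epoxide from the E alkene is written stereospecifically into the (1R,15R) pair of 19 and no induction between the two centres is asked for. Site selectivity within the epoxide follows from substitution (secondary C1 against fully substituted C15), and α-selectivity within the allyl anion follows from sulfur, which localises charge on C2, and from the fully substituted γ-carbon C4. The alkenes are not touched, since C3=C4 keeps its double-bond character in the α-thio anion and the other allylic positions are far less acidic. Ring closure has to beat intermolecular opening, which is secured by high dilution, by the release of epoxide strain and by the planar alkene units that cut down the free rotors of the chain. The configuration at C2 is of no consequence because sulfur is removed in step 12.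

Step 12
Reactants: 18 2-(phenylsulfanyl) derivative of 19
Product: 19 (2R)-2-[(1R,3Z,7E,11Z)-4-(hydroxymethyl)-8,12-dimethylcyclotetradeca-3,7,11-trien-1-yl]-6-methylhept-5-en-2-ol
Conditions: Li, EtNH2, THF, −78 °C; then solid NH4Cl
Reagents that add atoms: none
Why: Dissolving-metal cleavage of an allylic C–S bond, the standard end of Biellmann-type couplings; the R–CH(SPh)–CH=C(R)R pattern is the one for which protonation at the former C–S carbon, with the trisubstituted alkene kept, is the rule. Both hydroxyls are present as lithium alkoxides, which protects the allylic C20–O bond from cleavage and keeps C2 cis to C20 by chelation, and isolated trisubstituted alkenes are not reduced at −78 °C.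

## Compound list

1 | β-myrcene (7-methyl-3-methylideneocta-1,6-diene) | C=CC(=C)CCC=C(C)C | starting material
2 | (2E)-2-methyl-6-methylideneocta-2,7-dien-1-ol | C=CC(=C)CC/C=C(\C)CO | intermediate
3 | (6E)-8-bromo-7-methyl-3-methylideneocta-1,6-diene | C=CC(=C)CC/C=C(\C)CBr | intermediate
4 | nerol [(2Z)-3,7-dimethylocta-2,6-dien-1-ol] | CC(C)=CCC/C(C)=C\CO | starting material
5 | neryl chloride [(2Z)-1-chloro-3,7-dimethylocta-2,6-diene] | CC(C)=CCC/C(C)=C\CCl | intermediate
6 | nerylbarium chloride | CC(C)=CCC/C(C)=C\C[Ba]Cl | intermediate
7 | (6E,10Z)-7,11,15-trimethyl-3-methylidenehexadeca-1,6,10,14-tetraene | C=CC(=C)CC/C=C(\C)CC/C=C(/C)CCC=C(C)C | intermediate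
8 | (2E,6Z,10E)-2,6,10-trimethyl-14-methylidenehexadeca-2,6,10,15-tetraen-1-ol | C=CC(=C)CC/C=C(\C)CC/C=C(/C)CC/C=C(\C)CO | intermediate
9 | {(2R,3R)-3-[(3Z,7E)-3,7-dimethyl-11-methylidenetrideca-3,7,12-trien-1-yl]-2-methyloxiran-2-yl}methanol | OC[C@@]1(C)O[C@@H]1CC/C(C)=C\CC/C(C)=C/CCC(=C)C=C | intermediate
10 | p-toluenesulfonate of 9 | Cc1ccc(cc1)S(=O)(=O)OC[C@@]1(C)O[C@@H]1CC/C(C)=C\CC/C(C)=C/CCC(=C)C=C | intermediate
11 | prenyl chloride (1-chloro-3-methylbut-2-ene) | CC(C)=CCCl | starting material
12 | prenylmagnesium chloride | CC(C)=CC[Mg]Cl | intermediate
13 | (2R,3R)-3-[(3Z,7E)-3,7-dimethyl-11-methylidenetrideca-3,7,12-trien-1-yl]-2-methyl-2-(4-methylpent-3-en-1-yl)oxirane | CC(C)=CCC[C@@]1(C)O[C@@H]1CC/C(C)=C\CC/C(C)=C/CCC(=C)C=C | intermediate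
14 | (E)-1,4-bis(pinacolboronate) from 13 (Bpin on C2 and on C20, alkene C3=C4) | CC(C)=CCC[C@@]1(C)O[C@@H]1CC/C(C)=C\CC/C(C)=C/CC/C(CB2OC(C)(C)C(C)(C)O2)=C/CB2OC(C)(C)C(C)(C)O2 | intermediate
15 | (2Z)-2-{(3E,7Z)-4,8-dimethyl-10-[(2R,3R)-3-methyl-3-(4-methylpent-3-en-1-yl)oxiran-2-yl]deca-3,7-dien-1-yl}but-2-ene-1,4-diol | CC(C)=CCC[C@@]1(C)O[C@@H]1CC/C(C)=C\CC/C(C)=C/CC/C(CO)=C/CO | intermediate
16 | (2Z)-2-{(3E,7Z)-4,8-dimethyl-10-[(2R,3R)-3-methyl-3-(4-methylpent-3-en-1-yl)oxiran-2-yl]deca-3,7-dien-1-yl}-4-(phenylsulfanyl)but-2-en-1-ol | CC(C)=CCC[C@@]1(C)O[C@@H]1CC/C(C)=C\CC/C(C)=C/CC/C(CO)=C/CSc1ccccc1 | intermediate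
17 | O,C2-dilithio derivative of 16 | CC(C)=CCC[C@@]1(C)O[C@@H]1CC/C(C)=C\CC/C(C)=C/CC/C(CO[Li])=C/C([Li])Sc1ccccc1 | intermediate
18 | 2-(phenylsulfanyl) derivative of 19 (both epimers at C2) | CC(C)=CCC[C@@](C)(O)[C@H]1C(Sc2ccccc2)/C=C(\CO)CC/C=C(\C)CC/C=C(/C)CC1 | intermediate
19 | (2R)-2-[(1R,3Z,7E,11Z)-4-(hydroxymethyl)-8,12-dimethylcyclotetradeca-3,7,11-trien-1-yl]-6-methylhept-5-en-2-ol | CC(C)=CCC[C@@](C)(O)[C@H]1C/C=C(\CO)CC/C=C(\C)CC/C=C(/C)CC1 | target

## Step count and least certain steps

Total step count: 12. Longest linear sequence: 11 steps (1 to 19 by steps 1, 2 and 4 to 12); step 3 is the one-step side branch.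

**Step 11 (key step).**
- Most likely failure: the closure may be too slow. Intermolecular epoxide opening would then build oligomers, the anion would be quenched by proton transfer, or residual base would isomerise the epoxide to an allylic alcohol. Attack through the γ-carbon C4 is a lesser risk.
- Fallback: it sets out from 15 and comes back at 19. The C2 hydroxyl of 15 is exchanged for chloride with NCS and Me2S to give the C2 allylic chloride F1. Bu3SnLi displaces the chloride to give the C2 allylstannane F2. Two equivalents of MeLi at −78 °C under high dilution first deprotonate C20–OH and then exchange tin for lithium.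
- Why this helps: the unstabilised, alkoxide-chelated allyllithium is far more nucleophilic than 17 and is formed without any free base next to the epoxide. Its closure would give 19 directly, so step 12 falls away.

**Step 10.**
- Most likely failure: incomplete discrimination between the two primary allylic hydroxyls, double substitution, and cyclodehydration of the cis-enediol to a dihydrofuran through attack of the free hydroxyl on the activated one.
- Fallback: it sets out from 15 and comes back at 16. Both oxygens are tied up with SOCl2 and Et3N as the seven-membered cyclic sulfite F3. This can neither cyclise nor react twice. PhSNa in DMF at 0 °C then opens it by SN2 attack at the more reactive γ,γ-disubstituted allylic carbon C2. The sulfite half-ester left on the C20 oxygen loses SO2 on aqueous work-up.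

**Step 8.**
- Most likely failure: coupling through the substituted γ-carbon of the prenyl reagent, slow displacement at the carbon next to the fully substituted C15 so that opening of the epoxide at C1 competes, and homocoupling of the Grignard reagent.
- Fallback: it sets out from 10 and comes back at 13. Compound 10 is alkylated with lithiated 3-methylbut-2-enyl phenyl sulfone (n-BuLi, THF, DMPU, −78 °C). The charge of this anion sits on the carbon next to sulfur, so only α-coupling is possible, and the product is the C17 phenyl sulfone F4. The sulfonyl group is then removed by zerovalent-palladium-catalysed hydride transfer (Pd(PPh3)4, NaBH4), which leaves an isolated epoxide alone.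

**Step 12.**
- Most likely failure: protonation of the allyl anion at C4 with shift of the double bond to C2=C3, partial loss of the geometry at C3=C4, or reductive loss of the allylic C20 oxygen.
- Fallback: it sets out from 18 and comes back at 19. The sulfide is oxidised with Oxone (2KHSO5·KHSO4·K2SO4) in aqueous methanol at 0 °C to the C2 phenyl sulfone F5. The sulfonyl group is replaced by hydride with PdCl2(dppp) and LiHBEt3. A π-allylpalladium intermediate then takes up hydride at the less substituted terminus C2, in place of a free allyl anion.

**Step 4.**
- Most likely failure: loss of the Z geometry or γ-coupling if the allylbarium warms, homocoupling, and electron transfer to the diene if unconsumed metal remains.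
- Fallback: it sets out from 3 (with 5) and comes back at 7. PhSO2Na in DMF converts 3 into the C9 allylic phenyl sulfone F6. Its lithio derivative is alkylated with 5 by SN2 displacement, which keeps the Z alkene, to give the coupled C9 sulfone F7. PdCl2(dppp) with LiHBEt3 then removes the sulfonyl group next to the E alkene.

## Further compounds

F1 | step 11 | C2 allylic chloride from 15 | CC(C)=CCC[C@@]1(C)O[C@@H]1CC/C(C)=C\CC/C(C)=C/CC/C(CO)=C/CCl
F2 | step 11 | C2 allyl(tributyl)stannane | CC(C)=CCC[C@@]1(C)O[C@@H]1CC/C(C)=C\CC/C(C)=C/CC/C(CO)=C/C[Sn](CCCC)(CCCC)CCCC
F3 | step 10 | seven-membered cyclic sulfite of 15 (4,7-dihydro-1,3,2-dioxathiepine 2-oxide) | CC(C)=CCC[C@@]1(C)O[C@@H]1CC/C(C)=C\CC/C(C)=C/CC/C1=C/COS(=O)OC1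
F4 | step 8 | C17 phenyl sulfone of 13 | CC(C)=CC(C[C@@]1(C)O[C@@H]1CC/C(C)=C\CC/C(C)=C/CCC(=C)C=C)S(=O)(=O)c1ccccc1
F5 | step 12 | C2 phenyl sulfone corresponding to 18 | CC(C)=CCC[C@@](C)(O)[C@H]1C(S(=O)(=O)c2ccccc2)/C=C(\CO)CC/C=C(\C)CC/C=C(/C)CC1
F6 | step 4 | C9 allylic phenyl sulfone from 3 | C=CC(=C)CC/C=C(\C)CS(=O)(=O)c1ccccc1
F7 | step 4 | coupled C9 phenyl sulfone of 7 | C=CC(=C)CC/C=C(\C)C(C/C=C(/C)CCC=C(C)C)S(=O)(=O)c1ccccc1
A1 | alternative 1 | acyclic pentaene diol, 19 opened at C11=C12 with a CH2 cap on each end | CC(C)=CCC[C@@](C)(O)[C@H](CCC(C)=C)C/C=C(\CO)CC/C=C(\C)CCC=C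
A2 | alternative 2 | seventeen-membered bis-allylic ether (O between C2 and C23, C20 as TBS ether) | O1C/C=C(\CO[Si](C)(C)C(C)(C)C)CC/C=C(\C)CC/C=C(/C)CC/C=C(/CCC=C(C)C)C1
A3 | alternative 2 | ring-contracted carbocycle with C2 hydroxyl and C15=C23 methylidene | CC(C)=CCCC(=C)[C@H]1C(O)/C=C(\CO[Si](C)(C)C(C)(C)C)CC/C=C(\C)CC/C=C(/C)CC1
A4 | alternative 3 | (2Z)-2-[(3E,7Z,11E)-4,8,12,16-tetramethylheptadeca-3,7,11,15-tetraen-1-yl]but-2-ene-1,4-diol | CC(C)=CCC/C(C)=C/CC/C(C)=C\CC/C(C)=C/CC/C(CO)=C/CO
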